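**Plan**

Target numbering: C1 = C(CH3)(CH=CHBr), C2 = CHBr, C3 = CH2, C4 = CHCl, C5 = C(CH3)Cl, C6 = CH2.
Retrosynthesis cuts, in order: C5–Cl (HCl across C5=C6), C4–Cl (from C4–O with inversion), the bromovinyl C=C (from a C1 aldehyde), then C1–C2 and C3–C4 together in a [4+2] event, which leaves a 3-carbomethoxy-5-methyl-2-pyrone and vinyl bromide.
Enabling feature: C1 and C4 lie 1,4 across the cyclohexane, the C1 methyl is trans to the C4 chlorine, and C2–C3 is a bare CHBr–CH2 unit. Tying the C1 methyl carbon to the C4 heteroatom as a C(=O)–O bridge turns C1–C6–C5–C4 into the locked s-cis diene of a 2-pyrone, so the fully substituted diene terminus C1 can react.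
Forward: the pyrone ring is made first; the cycloaddition closes the carbocycle as a 2-oxabicyclo[2.2.2]octenone; the lactone bridge is then unravelled (C=O to CH3, O to allylic OH), the ester becomes the (E)-bromovinyl group, OH becomes Cl, and HCl addition finishes.
Stereochemistry: the chiral Cu(II) catalyst sets C1, C2 (Br endo, cis to the ester) and the C4–O bond in the cycloaddition; C4–Cl comes from SN2 inversion of that C–O bond; C5 comes from axial chloride capture, which is also the thermodynamic epimer.

Key step: step 3

Assumption: the (S,S)-tert-butyl-bis(oxazoline) ligand is taken to leave open the pyrone face that leads to (1S,4S,8S)-6; if the facial sense proves opposite, the (R,R)-ligand is used with no other change.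

**Route**

Step 1
Reactants: 1 (2E)-3-ethoxy-2-methylprop-2-enal (3-ethoxymethacrolein); 2 dimethyl malonate
Product: 3 dimethyl 2-[(2E)-3-ethoxy-2-methylprop-2-en-1-ylidene]propanedioate
Conditions: Ac2O, ZnCl2 (cat.), 100 °C
Reagents that add atoms: none
Why: Knoevenagel condensation of the malonate with a vinylogous formate ester under the Ac2O/ZnCl2 conditions used for alkoxymethylene- and alkoxyallylidene-malonates should give the push–pull dienyl diester; no stereocentre forms and the alkene geometry is irrelevant because it equilibrates in step 2.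

Step 2
Reactants: 3 dimethyl 2-[(2E)-3-ethoxy-2-methylprop-2-en-1-ylidene]propanedioate
Product: 4 methyl 5-methyl-2-oxo-2H-pyran-3-carboxylate
Conditions: HCO2H/H2O (9:1), 90 °C
Reagents that add atoms: water, O
Why: Acid hydrolysis of the enol ether gives the dienol, whose (Z)-form lactonises onto the cis ester with loss of methanol (2-pyrone synthesis by enol lactonisation), the pyrone being the thermodynamic sink.

Step 3
Reactants: 4 methyl 5-methyl-2-oxo-2H-pyran-3-carboxylate; 5 vinyl bromide (bromoethene)
Product: 6 methyl (1S,4S,8S)-8-bromo-6-methyl-3-oxo-2-oxabicyclo[2.2.2]oct-5-ene-4-carboxylate (Br endo: syn to the C5=C6 bridge, anti to the lactone bridge)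
Conditions: [Cu((S,S)-t-Bu-box)](SbF6)2 (10 mol %), vinyl bromide (10 equiv, condensed), 4 Å MS, CH2Cl2, sealed tube, −20 °C → rt
Reagents that add atoms: none
Why: Proposed new method: an inverse-electron-demand [4+2] cycloaddition in which the Cu(II)–bis(oxazoline) Lewis acid chelates the lactone and ester carbonyls of 4 and lowers the diene LUMO, while vinyl bromide, whose π-HOMO is raised and polarised toward CH2 by the bromine lone pair, bonds through CH2 to pyrone C6 and through CHBr to pyrone C3 in a concerted, asynchronous, suprafacial–suprafacial event; the closest known reaction type is the chiral-Lewis-acid-catalysed cycloaddition of 3-carbomethoxy-2-pyrones with vinyl ethers, vinyl sulfides and styrenes. The one operation closes the six-membered carbocycle (pyrone C3–C6 plus the two alkene carbons) by intermolecular [4π+2π] closure and so creates the 2-oxabicyclo[2.2.2]octene, the former pyrone C(=O)–O unit remaining as the bridge. C4 and C1 of 6 are formed cis across the ring because both new bonds form on one face of the planar pyrone; C8 is set by the endo transition state, which places Br under the diene and away from the chelated carbonyls and the ligand, hence anti to the lactone bridge and cis to the ester; the absolute sense comes from the pyrone face left open by the tert-butyl groups of the ligand. The step needs regio-, endo- and enantiofacial selectivity and survival of the adduct: regiochemistry should follow from pairing the most electrophilic terminus C6 (δ-carbon of the doubly activated dienoate) with the nucleophilic CH2, and the low temperature should prevent retro-[4+2] loss of CO2.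

Step 4
Reactants: 6 methyl (1S,4S,8S)-8-bromo-6-methyl-3-oxo-2-oxabicyclo[2.2.2]oct-5-ene-4-carboxylate
Product: 7 methyl (1S,4R,8S)-8-bromo-3-hydroxy-6-methyl-2-oxabicyclo[2.2.2]oct-5-ene-4-carboxylate (lactol, both C3 epimers)
Conditions: DIBAL-H (1.1 equiv), CH2Cl2, −78 °C; aq. Rochelle salt
Reagents that add atoms: none
Why: Partial reduction of a lactone to the lactol with DIBAL-H: the strained bridged lactone, locked in the reactive (E)-ester geometry, should be attacked before the acyclic methyl ester, and the bridged tetrahedral aluminate should not collapse until work-up; no ring stereocentre is touched.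

Step 5
Reactants: 7 methyl (1S,4R,8S)-8-bromo-3-hydroxy-6-methyl-2-oxabicyclo[2.2.2]oct-5-ene-4-carboxylate
Product: 10 methyl (1S,4S,6S)-6-bromo-4-hydroxy-1,3-dimethylcyclohex-2-ene-1-carboxylate, via open-chain tosylhydrazone 8 (not isolated), via alkyl diazene 9 (not isolated)
Conditions: TsNHNH2, AcOH (cat.), 4 Å MS, CHCl3, rt; then catecholborane (3 equiv), 0 °C → rt; then NaOAc·3H2O, 60 °C
Reagents that add atoms: none
Why: Caglioti-type reductive deoxygenation (catecholborane variant): the lactol opens to the hydroxy aldehyde and condenses to tosylhydrazone 8, hydride adds to C=N, acetate-induced loss of sulfinate gives diazene 9, and loss of N2 leaves the methyl group, under conditions that should spare the ester, the secondary bromide and the alkene and leave every stereocentre untouched.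

Step 6
Reactants: 10 methyl (1S,4S,6S)-6-bromo-4-hydroxy-1,3-dimethylcyclohex-2-ene-1-carboxylate
Product: 11 (1S,4S,6S)-6-bromo-4-hydroxy-1,3-dimethylcyclohex-2-ene-1-carbaldehyde
Conditions: DIBAL-H (2.2 equiv), CH2Cl2, −78 °C; MeOH quench at −78 °C, then aq. Rochelle salt
Reagents that add atoms: none
Why: DIBAL-H partial reduction of an ester to the aldehyde: the first equivalent is consumed by the hydroxyl, and the tetrahedral aluminate of the hindered α-quaternary ester should persist at −78 °C until the cold quench; the aldehyde is trans to the C4 oxygen and cannot close to a lactol.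

Step 7
Reactants: 11 (1S,4S,6S)-6-bromo-4-hydroxy-1,3-dimethylcyclohex-2-ene-1-carbaldehyde
Product: 12 (1S,4S,5S)-5-bromo-4-[(E)-2-bromoethenyl]-2,4-dimethylcyclohex-2-en-1-ol
Conditions: CHBr3 (2 equiv), CrBr2 (6 equiv), THF, 0 °C → rt
Reagents that add atoms: bromoform, BrC(Br)Br
Why: Takai olefination: the gem-dichromium reagent from CHBr3 and Cr(II) adds to the aldehyde and eliminates to the (E)-bromoalkene, CrBr2 being used so that no chloride scrambles into the vinyl halide, and Cr(II) should leave the unactivated secondary bromide and the free allylic alcohol alone.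

Step 8
Reactants: 12 (1S,4S,5S)-5-bromo-4-[(E)-2-bromoethenyl]-2,4-dimethylcyclohex-2-en-1-ol
Product: 13 (3S,4S,6R)-4-bromo-3-[(E)-2-bromoethenyl]-6-chloro-1,3-dimethylcyclohex-1-ene
Conditions: PPh3, hexachloroacetone, CH2Cl2, 0 °C
Reagents that add atoms: hexachloroacetone, ClC(Cl)(Cl)C(=O)C(Cl)(Cl)Cl
Why: Appel-type chlorination with PPh3/hexachloroacetone, which converts allylic alcohols into chlorides by direct SN2 displacement of the alkoxyphosphonium ion: inversion turns the lactone-derived C–O bond (trans to Br) into the C–Cl bond cis to Br, and SN2′ is disfavoured because the distal alkene carbon is flanked by the quaternary centre.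

Step 9
Reactants: 13 (3S,4S,6R)-4-bromo-3-[(E)-2-bromoethenyl]-6-chloro-1,3-dimethylcyclohex-1-ene
Product: 14 (1S,2S,4R,5S)-2-bromo-1-[(E)-2-bromoethenyl]-4,5-dichloro-1,5-dimethylcyclohexane
Conditions: HCl (g, saturated), CH2Cl2, −20 → 0 °C
Reagents that add atoms: hydrogen chloride, Cl
Why: Markovnikov hydrochlorination: protonation at the CH terminus gives the tertiary cation at C5, and chloride should be captured axially in the chair that keeps Br, the secondary Cl and both methyls equatorial; the other epimer would force the C5 methyl syn-diaxial to the bromovinyl group and tertiary chlorides form reversibly under HCl, so kinetic and thermodynamic preferences both point to the (5S) chloride.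

**Compound list**

1 | (2E)-3-ethoxy-2-methylprop-2-enal | CCO/C=C(\C)C=O | starting material
2 | dimethyl malonate | COC(=O)CC(=O)OC | starting material
3 | dimethyl 2-[(2E)-3-ethoxy-2-methylprop-2-en-1-ylidene]propanedioate | CCO/C=C(\C)C=C(C(=O)OC)C(=O)OC | intermediate
4 | methyl 5-methyl-2-oxo-2H-pyran-3-carboxylate | COC(=O)C1=CC(C)=COC1=O | intermediate
5 | vinyl bromide | C=CBr | starting material
6 | methyl (1S,4S,8S)-8-bromo-6-methyl-3-oxo-2-oxabicyclo[2.2.2]oct-5-ene-4-carboxylate | CC1=C[C@@]2(C(=O)OC)[C@@H](Br)C[C@@H]1OC2=O | intermediate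
7 | methyl (1S,4R,8S)-8-bromo-3-hydroxy-6-methyl-2-oxabicyclo[2.2.2]oct-5-ene-4-carboxylate (C3 epimers) | CC1=C[C@@]2(C(=O)OC)[C@@H](Br)C[C@@H]1OC2O | intermediate
8 | methyl (1R,4S,6S)-6-bromo-4-hydroxy-3-methyl-1-{(E)-[2-(4-methylbenzenesulfonyl)hydrazinylidene]methyl}cyclohex-2-ene-1-carboxylate | CC1=C[C@@](/C=N/NS(=O)(=O)c2ccc(C)cc2)(C(=O)OC)[C@@H](Br)C[C@@H]1O | intermediate
9 | methyl (1R,4S,6S)-6-bromo-1-(diazenylmethyl)-4-hydroxy-3-methylcyclohex-2-ene-1-carboxylate | CC1=C[C@@](CN=N)(C(=O)OC)[C@@H](Br)C[C@@H]1O | intermediate
10 | methyl (1S,4S,6S)-6-bromo-4-hydroxy-1,3-dimethylcyclohex-2-ene-1-carboxylate | CC1=C[C@@](C)(C(=O)OC)[C@@H](Br)C[C@@H]1O | intermediate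
11 | (1S,4S,6S)-6-bromo-4-hydroxy-1,3-dimethylcyclohex-2-ene-1-carbaldehyde | CC1=C[C@@](C)(C=O)[C@@H](Br)C[C@@H]1O | intermediate
12 | (1S,4S,5S)-5-bromo-4-[(E)-2-bromoethenyl]-2,4-dimethylcyclohex-2-en-1-ol | CC1=C[C@@](C)(/C=C/Br)[C@@H](Br)C[C@@H]1O | intermediate
13 | (3S,4S,6R)-4-bromo-3-[(E)-2-bromoethenyl]-6-chloro-1,3-dimethylcyclohex-1-ene | CC1=C[C@@](C)(/C=C/Br)[C@@H](Br)C[C@H]1Cl | intermediate
14 | (1S,2S,4R,5S)-2-bromo-1-[(E)-2-bromoethenyl]-4,5-dichloro-1,5-dimethylcyclohexane | C[C@]1(Cl)C[C@@](C)(/C=C/Br)[C@@H](Br)C[C@H]1Cl | target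

Total step count: 9. Longest linear sequence: 9 steps (from 1).

**Steps most likely to fail**

1. Step 3 (Proposed new method). Vinyl bromide may be too weak a π-nucleophile, so that no cycloaddition occurs at temperatures the adduct survives, and forcing the reaction leads to retro-[4+2] loss of CO2 and aromatisation. The fallback uses known chemistry and sets out from 4. The same catalysed inverse-demand cycloaddition with tert-butyl vinyl ether, a known partner class for 3-carbomethoxy-2-pyrones, should give the endo tert-butyl ether methyl (1S,4S,8S)-8-tert-butoxy-6-methyl-3-oxo-2-oxabicyclo[2.2.2]oct-5-ene-4-carboxylate F1. TFA (CH2Cl2, 0 °C) frees the endo alcohol methyl (1S,4S,8S)-8-hydroxy-6-methyl-3-oxo-2-oxabicyclo[2.2.2]oct-5-ene-4-carboxylate F2. Quinoline-8-sulfonyl chloride/DMAP gives the chelating sulfonate methyl (1S,4S,8S)-6-methyl-3-oxo-8-(quinolin-8-ylsulfonyloxy)-2-oxabicyclo[2.2.2]oct-5-ene-4-carboxylate F3. TiBr4 (CH2Cl2, −78 °C → rt) should then exchange the sulfonate for bromide with retention (Ti-assisted front-side delivery), which comes back to the route at 6.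

2. Step 9. Protonation of the alkene, deactivated by the allylic chlorine, may be slow enough for the allylic chloride to ionise (loss of configuration at C4, allylic transposition), and chloride capture may show poor facial selectivity. The fallback sets out from 13. Mukaiyama hydration by hydrogen-atom transfer (Mn(dpm)3 cat., PhSiH3, O2, i-PrOH, 0 °C) places oxygen at the tertiary carbon without any cation and should give the tertiary alcohol (2R,4S,5S)-4-bromo-5-[(E)-2-bromoethenyl]-2-chloro-1,5-dimethylcyclohexan-1-ol F4 as either C1 epimer. Brief treatment with HCl in Et2O at −20 °C then converts it by SN1 substitution under thermodynamic control, which comes back to the route at 14.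

3. Step 4. Hydride may also attack the methyl ester, or the lactol may be over-reduced. The fallback sets out from 6. NaBH4 (MeOH/THF, 0 °C) opens only the strained lactone, all the way to the diol methyl (1R,4S,6S)-6-bromo-4-hydroxy-1-(hydroxymethyl)-3-methylcyclohex-2-ene-1-carboxylate F5. TEMPO (cat.)/PhI(OAc)2 (CH2Cl2, rt) then oxidises the primary alcohol selectively, and the cis hydroxy aldehyde closes to the lactol, which comes back to the route at 7; any over-oxidised material is 6 and is recycled.

**Further compounds**

F1 | step 3 | methyl (1S,4S,8S)-8-tert-butoxy-6-methyl-3-oxo-2-oxabicyclo[2.2.2]oct-5-ene-4-carboxylate | CC1=C[C@@]2(C(=O)OC)[C@@H](OC(C)(C)C)C[C@@H]1OC2=O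
F2 | step 3 | methyl (1S,4S,8S)-8-hydroxy-6-methyl-3-oxo-2-oxabicyclo[2.2.2]oct-5-ene-4-carboxylate | CC1=C[C@@]2(C(=O)OC)[C@@H](O)C[C@@H]1OC2=O
F3 | step 3 | methyl (1S,4S,8S)-6-methyl-3-oxo-8-(quinolin-8-ylsulfonyloxy)-2-oxabicyclo[2.2.2]oct-5-ene-4-carboxylate | CC1=C[C@@]2(C(=O)OC)[C@@H](OS(=O)(=O)c3cccc4cccnc34)C[C@@H]1OC2=O
F4 | step 9 | (2R,4S,5S)-4-bromo-5-[(E)-2-bromoethenyl]-2-chloro-1,5-dimethylcyclohexan-1-ol (C1 epimers) | CC1(O)C[C@@](C)(/C=C/Br)[C@@H](Br)C[C@H]1Cl
F5 | step 4 | methyl (1R,4S,6S)-6-bromo-4-hydroxy-1-(hydroxymethyl)-3-methylcyclohex-2-ene-1-carboxylate | CC1=C[C@@](CO)(C(=O)OC)[C@@H](Br)C[C@@H]1O
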